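A small charge of racemization catalyst, 0.500% of the left-handed substrate charged, stood in each of these flasks, and I had to judge what it did to the excess.

all flasks: left-handed substrate 0.88 M; right-handed substrate 0.88 M; reagent 1.76 M; racemization catalyst 4.4 mM
- alpha: free catalyst 130 mM; the very flask that is asked about, followed so far
- beta: free catalyst 87 mM; run made earlier
- flask: free catalyst 130 mM; time 30 min

| run | time / min | left-handed product / % | right-handed product / % |
|---|---|---|---|
| alpha | 0.417 | 0.3 | 1.1 |
| alpha | 1.33 | 4.3 | 2.8 |
| alpha | 2.00 | 6.8 | 3.6 |
| alpha | 3.00 | 8.7 | 5.0 |
| alpha | 5.00 | 14.4 | 6.8 |
| alpha | 6.00 | 15.7 | 8.0 |
| beta | 5.00 | 10.4 | 6.2 |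
| beta | 10.0 | 18.2 | 10.1 |
| beta | 15.0 | 23.6 | 13.1 |
| beta | 20.0 | 27.0 | 15.7 |
| beta | 25.0 | 30.2 | 17.1 |
| beta | 30.0 | 33.1 | 18.7 |

(standard deviation of a reading: 0.5 percentage points)

- free catalyst is single-handed; left-handed substrate and right-handed substrate are mirror images of each other, charged as a racemate, each of them at the stated concentration
- reactions considered so far: left-handed substrate + racemization catalyst <-> right-handed substrate + racemization catalyst; reagent + free catalyst + right-handed substrate -> free catalyst + right-handed product; 2 reagent -> homo dimer; 2 free catalyst <-> resting dimer; reagent + free catalyst + left-handed substrate -> free catalyst + left-handed product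
- an excess is the difference of the two amounts in percent of their sum
- an excess is below zero if the other one leads

1. excess of left-handed product over right-handed product in the product at 1.5 min
2. excess of left-handed product over right-handed product in the product at 30 min
3. part of the left-handed substrate and right-handed substrate charged together that has reacted at 30 min

The bench rule for a racemate is kinetic resolution: the hands stay apart, and the logarithm of the fraction left of one hand over that of the other is the selectivity factor, constant through a run. I applied it to beta, counting each hand as half the charge, and it gave 1.76 at 5.00 min but 2.32 at 30.0 min. A constant should not climb like that, so this ratio marked the border of the rule.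

I then took the other end state, dynamic kinetic resolution: the two substrates stay level, like a feed kept constant, so the products form in one ratio at every conversion. That product ratio is then the selectivity factor itself, and beta's last readings give 1.77, a reading with its scatter. The plateau excess, the selectivity factor less one over the selectivity factor plus one, is the product excess while the substrates stay level: 27.8%. I expected it at both asked times in the flask, which differs from beta in its free catalyst, 130 mM against 87 mM.

The forecast, holding “racemization is keeping up”, gave 30% (26% to 34%) at 1.5 min, 27.5% (23.5% to 30.5%) at 30 min, and 59% (55% to 63%) reacted. My plateau excess lay lower than its early figure.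

The flask gave 28.5% at 1.5 min and 28.6% at 30 min, with 57.5% reacted, each inside the forecast's range and the later excess 0.80 percentage points from my plateau excess.

    left-handed substrate + racemization catalyst ⇌ right-handed substrate + racemization catalyst, rate k1*[racemization catalyst]*[left-handed substrate] forward; the back reaction follows from the equilibrium constant (k = 22.0 M⁻¹ s⁻¹)
    reagent + free catalyst + right-handed substrate → free catalyst + right-handed product (k = 0.00610 M⁻² s⁻¹)
    2 reagent → homo dimer (k = 8.10 × 10⁻⁵ M⁻¹ s⁻¹)
    2 free catalyst ⇌ resting dimer, settled at all times (K = 8.70 M⁻¹)
    reagent + free catalyst + left-handed substrate → free catalyst + left-handed product (k = 0.0110 M⁻² s⁻¹)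

Racemization ran throughout, its forward half-life as charged being 0.12 min, short against the 30 min of the run, and at 30.0 min the right-handed substrate led what was left by 0.0381%. Both product steps ran meanwhile on free catalyst steady at 48.0% of the catalyst charged, with 52.0% as resting dimer, while the reagent fell to 27.4% of its charge.

For the neighbour with 0.52 M of free catalyst, the plateau excess again gives 27.8%. The computed flask gave 28.5% at 30 min, with 76.0% reacted.

The earlier runs and the new flask were computed with constants of no real substance, and the scatter is random.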